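**Retrosynthetic overview**
1. Feature: ring F (sixth ring) is a benzene with oxygen on C1, C3, C4 and C5 and C–H on C2 and C6. Its two ether oxygens (on C1 and C4) are also the C6 oxygen of ring E and the C1 oxygen of ring G, so all six carbons of ring F can be grown between two phenol oxygens; rings B, D, H and J have the same pattern.
2. Target 49 ⇐ undecamer 48 by cleavage of 22 methyl and 5 ethyl ethers; 48 ⇐ benzannulation that builds ring F from the A–E ethynyl ether 36 (supplies C1, C2) and the G–K 4-aryloxy-3-ethoxycyclobutenone 47 (supplies C3–C6).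
3. 36 ⇐ the same benzannulation for ring B, then ring D, from ring A ethynyl ether 23 and two copies of catechol cyclobutenone 14, whose second oxygen carries a 1,2-dichlorovinyl group as a masked ethynyl ether.
4. 47 ⇐ ring H, then ring J, from ring G ethynyl ether 17, cyclobutenone 14 (ring I) and ring K cyclobutenone 28; then benzyl removal and cyclobutenone construction on the C1 oxygen of ring G.
5. All monomers ⇐ phenol O-alkylations only (trichloroethylene for ynol ethers; bromoacetate then ethoxyacetylene for cyclobutenones). Order of ring formation: B, D (left half) and H, J (right half), ring F last.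

Key step: step 24

Remark: every benzannulated ring inherits one ethyl ether from ethoxyacetylene, so both pentamers carry OEt on rings B, D, H and J as spectator groups that the last step removes with the methyl ethers; C4 of each cyclobutenone is racemic and is lost on aromatization, and the target has no stereocentre.

**Route**

Step 1
Reactants: 1 2,3,4-trimethoxybenzaldehyde
Product: 3 2,3,4-trimethoxyphenol, via aryl formate 2 (not isolated)
Conditions: mCPBA, CH2Cl2, 0 °C → rt; then K2CO3 (cat.), MeOH, rt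
Reagents that add atoms: 3-chloroperoxybenzoic acid, OOC(=O)c1cccc(Cl)c1
Why: Baeyer–Villiger oxidation of the electron-rich aldehyde should proceed with aryl migration to formate 2, which catalytic carbonate in methanol transesterifies to the phenol.

Step 2
Reactants: 3 2,3,4-trimethoxyphenol
Product: 4 2-hydroxy-3,4,5-trimethoxybenzaldehyde
Conditions: MgCl2, Et3N, (CH2O)n, MeCN, reflux; then 1 M HCl
Reagents that add atoms: paraformaldehyde (formaldehyde), C=O
Why: The magnesium-phenoxide-directed ortho-formylation (Casnati–Skattebøl reaction) can only reach C6, the single free ortho position, and so places the future second catechol oxygen next to the hydroxyl.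

Step 3
Reactants: 4 2-hydroxy-3,4,5-trimethoxybenzaldehyde; 5 trichloroethylene
Product: 6 2-[(E)-1,2-dichloroethenyl]oxy-3,4,5-trimethoxybenzaldehyde
Conditions: K2CO3, DMF, 70 °C
Reagents that add atoms: none
Why: Carbonate generates dichloroacetylene from 5, and anti addition of the phenoxide should give the (E)-1,2-dichlorovinyl ether, a robust masked ethynyl ether on the hindered oxygen (the future C6 oxygen of rings C, E, G and I).

Step 4
Reactants: 6 2-[(E)-1,2-dichloroethenyl]oxy-3,4,5-trimethoxybenzaldehyde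
Product: 8 2-[(E)-1,2-dichloroethenyl]oxy-3,4,5-trimethoxyphenol, via aryl formate 7 (not isolated)
Conditions: mCPBA, CH2Cl2, 0 °C → rt; then K2CO3 (cat.), MeOH, 0 °C
Reagents that add atoms: 3-chloroperoxybenzoic acid, OOC(=O)c1cccc(Cl)c1
Why: Baeyer–Villiger oxidation and formate methanolysis turn the formyl-bearing carbon into the unhindered catechol oxygen (future C1 oxygen), the electron-poor dichlorovinyl double bond being far less reactive toward the peracid than the aldehyde.

Step 5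
Reactants: 8 2-[(E)-1,2-dichloroethenyl]oxy-3,4,5-trimethoxyphenol; 9 ethyl bromoacetate
Product: 11 {2-[(E)-1,2-dichloroethenyl]oxy-3,4,5-trimethoxyphenoxy}acetic acid, via ethyl ester 10 (not isolated)
Conditions: K2CO3, DMF, rt; then LiOH, THF–H2O, rt; then 1 M HCl
Reagents that add atoms: lithium hydroxide, [Li+].[OH-]
Why: Williamson alkylation of the phenoxide with the α-bromo ester at room temperature and saponification in the same flask should give the aryloxyacetic acid without touching the dichlorovinyl ether.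

Step 6
Reactants: 11 {2-[(E)-1,2-dichloroethenyl]oxy-3,4,5-trimethoxyphenoxy}acetic acid; 12 ethoxyacetylene
Product: 14 racemic 4-{2-[(E)-1,2-dichloroethenyl]oxy-3,4,5-trimethoxyphenoxy}-3-ethoxycyclobut-2-en-1-one, via acid chloride 13 (not isolated)
Conditions: (COCl)2, DMF (cat.), CH2Cl2, 0 °C → rt; evaporate; then 12 (4 equiv), Et3N (slow addition), CH2Cl2, 0 °C → rt
Reagents that add atoms: none
Why: Triethylamine dehydrochlorinates 13 to the aryloxyketene, which undergoes (2+2) cycloaddition with ethoxyacetylene, the nucleophilic CH carbon of the alkyne bonding to the ketene carbonyl carbon so that OEt sits on C3 and OAr on the new sp3 carbon C4, formed as a racemate.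

Step 7
Reactants: 8 2-[(E)-1,2-dichloroethenyl]oxy-3,4,5-trimethoxyphenol
Product: 15 1-benzyloxy-2-[(E)-1,2-dichloroethenyl]oxy-3,4,5-trimethoxybenzene
Conditions: BnBr, K2CO3, DMF, rt
Reagents that add atoms: benzyl bromide, BrCc1ccccc1
Why: Williamson benzylation protects the future C1 oxygen of ring G in a form that tolerates n-BuLi and heating and is later removed by hydrogenolysis.

Step 8
Reactants: 15 1-benzyloxy-2-[(E)-1,2-dichloroethenyl]oxy-3,4,5-trimethoxybenzene
Product: 17 1-benzyloxy-2-ethynyloxy-3,4,5-trimethoxybenzene (ring G ethynyl ether), via lithium acetylide 16 (not isolated)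
Conditions: n-BuLi (2.3 equiv), THF, −78 → −40 °C; then H2O, −78 °C → rt
Reagents that add atoms: none
Why: n-BuLi dehydrochlorinates the dichlorovinyl ether to the chloroalkynyl ether and then exchanges chlorine for lithium, and protonation of 16 gives the terminal ethynyl ether; both positions ortho to this oxygen are substituted, so ortho-lithiation cannot compete.

Step 9
Reactants: 18 2,4,6-trimethoxybenzaldehyde
Product: 20 2,4,6-trimethoxyphenol, via aryl formate 19 (not isolated)
Conditions: mCPBA, CH2Cl2, 0 °C → rt; then K2CO3 (cat.), MeOH, rt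
Reagents that add atoms: 3-chloroperoxybenzoic acid, OOC(=O)c1cccc(Cl)c1
Why: Baeyer–Villiger oxidation with aryl migration followed by formate methanolysis, as in step 1, gives the ring A phenol.

Step 10
Reactants: 20 2,4,6-trimethoxyphenol; 5 trichloroethylene
Product: 21 2-[(E)-1,2-dichloroethenyl]oxy-1,3,5-trimethoxybenzene
Conditions: K2CO3, DMF, 70 °C
Reagents that add atoms: none
Why: The phenoxide, although flanked by two methoxy groups, should add anti to the small linear electrophile dichloroacetylene formed from 5 to give the (E)-dichlorovinyl ether.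

Step 11
Reactants: 21 2-[(E)-1,2-dichloroethenyl]oxy-1,3,5-trimethoxybenzene
Product: 23 2-ethynyloxy-1,3,5-trimethoxybenzene (ring A ethynyl ether), via lithium acetylide 22 (not isolated)
Conditions: n-BuLi (2.3 equiv), THF, −78 → −40 °C; then H2O, −78 °C → rt
Reagents that add atoms: none
Why: Dehydrochlorination and chlorine–lithium exchange by n-BuLi followed by protonation give the terminal aryl ethynyl ether, the ring C–H bonds being lithiated too slowly at −78 °C to interfere.

Step 12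
Reactants: 24 3,4,5-trimethoxyphenol; 9 ethyl bromoacetate
Product: 26 (3,4,5-trimethoxyphenoxy)acetic acid, via ethyl ester 25 (not isolated)
Conditions: K2CO3, DMF, rt; then LiOH, THF–H2O, rt; then 1 M HCl
Reagents that add atoms: lithium hydroxide, [Li+].[OH-]
Why: Williamson alkylation of the unhindered phenoxide and saponification in the same flask give the ring K aryloxyacetic acid.

Step 13
Reactants: 26 (3,4,5-trimethoxyphenoxy)acetic acid; 12 ethoxyacetylene
Product: 28 racemic 3-ethoxy-4-(3,4,5-trimethoxyphenoxy)cyclobut-2-en-1-one (ring K cyclobutenone), via acid chloride 27 (not isolated)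
Conditions: (COCl)2, DMF (cat.), CH2Cl2, 0 °C → rt; evaporate; then 12 (4 equiv), Et3N (slow addition), CH2Cl2, 0 °C → rt
Reagents that add atoms: none
Why: The aryloxyketene generated by dehydrochlorination of 27 adds ethoxyacetylene in a (2+2) cycloaddition with the same polarity-controlled regiochemistry as in step 6, giving racemic C4.

Step 14
Reactants: 23 2-ethynyloxy-1,3,5-trimethoxybenzene; 14 catechol cyclobutenone
Product: 30 A–B–C trimer (ring B 3-OMe 5-OEt; ring C O-dichlorovinyl), via ring B phenol 29 (not isolated)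
Conditions: 23 (1.5 equiv), PhMe, 80 → 110 °C, Ar; evaporate; then MeI, K2CO3, DMF, rt
Reagents that add atoms: iodomethane, CI
Why: The Danheiser benzannulation (4π opening of 14 to the vinylketene, regioselective (2+2) addition of 23, 4π opening, 6π closure, tautomerization) should build ring B with the ring A oxygen on C1 para to the ring C oxygen on C4, and methylation in the same flask caps the new C3 hydroxyl.

Step 15
Reactants: 30 A–B–C trimer dichlorovinyl ether
Product: 32 A–B–C trimer ethynyl ether (ethynyl on the C6 oxygen of ring C), via lithium acetylide 31 (not isolated)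
Conditions: n-BuLi (2.3 equiv), THF, −78 → −40 °C; then H2O, −78 °C → rt
Reagents that add atoms: none
Why: The dichlorovinyl ether carried through the benzannulation is unmasked by dehydrochlorination and chlorine–lithium exchange as in step 8, the alkyl aryl ethers being inert to n-BuLi at −78 °C.

Step 16
Reactants: 32 A–B–C trimer ethynyl ether; 14 catechol cyclobutenone
Product: 34 A–E pentamer dichlorovinyl ether (rings B and D 3-OMe 5-OEt), via ring D phenol 33 (not isolated)
Conditions: 14 (1.5 equiv), PhMe, 80 → 110 °C, Ar; evaporate; then MeI, K2CO3, DMF, rt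
Reagents that add atoms: iodomethane, CI
Why: A second Danheiser benzannulation builds ring D between the C6 oxygen of ring C (ynol ether carbon) and the C1 oxygen of ring E (cyclobutenone C4) under the same regiocontrol, followed by capping of the ring D hydroxyl.

Step 17
Reactants: 34 A–E pentamer dichlorovinyl ether
Product: 36 A–E pentamer ethynyl ether (ethynyl on the C6 oxygen of ring E), via lithium acetylide 35 (not isolated)
Conditions: n-BuLi (2.3 equiv), THF, −78 → −40 °C; then H2O, −78 °C → rt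
Reagents that add atoms: none
Why: Dehydrochlorination and chlorine–lithium exchange followed by protonation convert the ring E dichlorovinyl ether into the terminal ethynyl ether, with no C–H ortho to that oxygen available for lithiation.

Step 18
Reactants: 17 ring G ethynyl ether; 14 catechol cyclobutenone
Product: 38 G–H–I trimer (ring G 1-OBn; ring H 3-OMe 5-OEt; ring I O-dichlorovinyl), via ring H phenol 37 (not isolated)
Conditions: 17 (1.3 equiv), PhMe, 80 → 110 °C, Ar; evaporate; then MeI, K2CO3, DMF, rt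
Reagents that add atoms: iodomethane, CI
Why: The Danheiser benzannulation builds ring H between the C6 oxygen of ring G and the C1 oxygen of ring I, the benzyl and dichlorovinyl ethers being thermally inert spectators, and the ring H hydroxyl is capped in the same flask.

Step 19
Reactants: 38 G–H–I trimer dichlorovinyl ether
Product: 40 G–H–I trimer ethynyl ether (ethynyl on the C6 oxygen of ring I), via lithium acetylide 39 (not isolated)
Conditions: n-BuLi (2.3 equiv), THF, −78 → −40 °C; then H2O, −78 °C → rt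
Reagents that add atoms: none
Why: The dichlorovinyl ether is unmasked as in step 8, the benzyl ether tolerating n-BuLi at −78 °C.

Step 20
Reactants: 40 G–H–I trimer ethynyl ether; 28 ring K cyclobutenone
Product: 42 G–K pentamer benzyl ether (rings H and J 3-OMe 5-OEt), via ring J phenol 41 (not isolated)
Conditions: 28 (1.5 equiv), PhMe, 80 → 110 °C, Ar; evaporate; then MeI, K2CO3, DMF, rt
Reagents that add atoms: iodomethane, CI
Why: The Danheiser benzannulation builds ring J between the C6 oxygen of ring I and the ring K oxygen with the usual regiochemistry, and methylation caps the ring J hydroxyl before the later O-alkylation.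

Step 21
Reactants: 42 G–K pentamer benzyl ether
Product: 43 G–K pentamer phenol (free OH on C1 of ring G)
Conditions: H2 (1 atm), Pd/C, EtOAc–EtOH, rt
Reagents that add atoms: none
Why: Hydrogenolysis cleaves the benzyl aryl ether selectively because the molecule holds no other reducible group.

Step 22
Reactants: 43 G–K pentamer phenol; 9 ethyl bromoacetate
Product: 45 G–K pentamer aryloxyacetic acid, via ethyl ester 44 (not isolated)
Conditions: K2CO3, DMF, rt; then LiOH, THF–H2O, rt; then 1 M HCl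
Reagents that add atoms: lithium hydroxide, [Li+].[OH-]
Why: The ring G phenoxide has one free ortho position and should undergo Williamson alkylation as readily as monomer 8, and the ester is saponified in the same flask.

Step 23
Reactants: 45 G–K pentamer aryloxyacetic acid; 12 ethoxyacetylene
Product: 47 racemic G–K pentamer 4-aryloxy-3-ethoxycyclobut-2-en-1-one, via acid chloride 46 (not isolated)
Conditions: (COCl)2, DMF (cat.), CH2Cl2, 0 °C → rt; evaporate; then 12 (6 equiv), Et3N (slow addition), CH2Cl2, 0 °C → rt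
Reagents that add atoms: none
Why: The ketene–ethoxyacetylene (2+2) cycloaddition already used for 14 and 28 is repeated on the pentamer, excess alkyne and slow base addition keeping the aryloxyketene concentration low against dimerization.

Step 24
Reactants: 36 A–E pentamer ethynyl ether; 47 G–K pentamer cyclobutenone
Product: 48 undecamer with ring F as phenol (OH on C3, OEt on C5)
Conditions: 36 (1.2 equiv), PhMe (0.3 M), 80 → 110 °C, sealed tube, Ar
Reagents that add atoms: none
Why: Heating opens 47 by 4π electrocyclic cleavage of the C1–C4 bond to the (aryloxy)(ethoxy)vinylketene, the donor aryloxy group rotating outward so that the terminal hydrogen points inward; the ketene C=C then adds ynol ether 36 in a (2+2) cycloaddition, the 4-vinylcyclobutenone opens (4π) to a dienylketene, and a thermal disrotatory 6π electrocyclization followed by tautomerization gives the phenol. This is the Danheiser benzannulation of cyclobutenones with alkoxyalkynes, here with an aryl ynol ether and a 4-aryloxy-3-ethoxy pattern that is untested at this size, which is why steps 14, 16, 18 and 20 run the same reaction first on small partners. Ring F is the only ring closed, by 6π electrocyclization between the former carbonyl carbon (C3) and the former C4 after the alkyne has been inserted as C1–C2 (new bonds C2–C3 and C1–C6). No stereocentre is created, and the racemic C4 of 47 becomes the sp2 carbon C4 of ring F. The step needs the regiochemistry of the ketene–alkyne addition, which the polarity of the partners secures: the electron-rich terminal CH carbon of the ynol ether bonds to the electrophilic ketene carbonyl carbon, so the ring E oxygen ends on C1 para to the ring G oxygen on C4, with OH on C3 and OEt on C5. The aryl ethynyl ether has no β-hydrogen for retro-ene loss of ketene on heating, and both crowded C–O bonds of ring F exist before the step (on the sp carbon of 36 and the sp3 carbon of 47), so no diaryl ether bond has to be forged under steric pressure.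

Step 25
Reactants: 48 undecamer ring F phenol
Product: 49 CNP0245174.0 (target)
Conditions: BBr3 (excess), CH2Cl2, −78 °C → rt; then H2O, 0 °C; isolation under Ar
Reagents that add atoms: none
Why: BBr3 cleaves the 22 methyl and 5 ethyl aryl ethers by bromide attack at the alkyl carbon of the boron-complexed ethers, while the ten diaryl ether bonds, which offer no sp3 carbon, should stay intact.

**Compound list**
1 | 2,3,4-trimethoxybenzaldehyde | COc1ccc(C=O)c(OC)c1OC | starting material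
2 | 2,3,4-trimethoxyphenyl formate | COc1ccc(OC=O)c(OC)c1OC | intermediate
3 | 2,3,4-trimethoxyphenol | COc1ccc(O)c(OC)c1OC | intermediate
4 | 2-hydroxy-3,4,5-trimethoxybenzaldehyde | O=Cc1cc(OC)c(OC)c(OC)c1O | intermediate
5 | trichloroethylene | ClC=C(Cl)Cl | starting material
6 | 2-[(E)-1,2-dichloroethenyl]oxy-3,4,5-trimethoxybenzaldehyde | O=Cc1cc(OC)c(OC)c(OC)c1O/C(Cl)=C\Cl | intermediate
7 | 2-[(E)-1,2-dichloroethenyl]oxy-3,4,5-trimethoxyphenyl formate | O=COc1cc(OC)c(OC)c(OC)c1O/C(Cl)=C\Cl | intermediate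
8 | 2-[(E)-1,2-dichloroethenyl]oxy-3,4,5-trimethoxyphenol (differentiated catechol for rings C, E, G, I) | Oc1cc(OC)c(OC)c(OC)c1O/C(Cl)=C\Cl | intermediate
9 | ethyl bromoacetate | CCOC(=O)CBr | starting material
10 | ethyl {2-[(E)-1,2-dichloroethenyl]oxy-3,4,5-trimethoxyphenoxy}acetate | CCOC(=O)COc1cc(OC)c(OC)c(OC)c1O/C(Cl)=C\Cl | intermediate
11 | {2-[(E)-1,2-dichloroethenyl]oxy-3,4,5-trimethoxyphenoxy}acetic acid | OC(=O)COc1cc(OC)c(OC)c(OC)c1O/C(Cl)=C\Cl | intermediate
12 | ethoxyacetylene | CCOC#C | starting material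
13 | {2-[(E)-1,2-dichloroethenyl]oxy-3,4,5-trimethoxyphenoxy}acetyl chloride | ClC(=O)COc1cc(OC)c(OC)c(OC)c1O/C(Cl)=C\Cl | intermediate
14 | racemic 4-{2-[(E)-1,2-dichloroethenyl]oxy-3,4,5-trimethoxyphenoxy}-3-ethoxycyclobut-2-en-1-one (catechol cyclobutenone for rings C, E, I) | CCOC1=CC(=O)C1Oc1cc(OC)c(OC)c(OC)c1O/C(Cl)=C\Cl | intermediate
15 | 1-benzyloxy-2-[(E)-1,2-dichloroethenyl]oxy-3,4,5-trimethoxybenzene | c1ccccc1COc1cc(OC)c(OC)c(OC)c1O/C(Cl)=C\Cl | intermediate
16 | lithium acetylide of 17 (lithium on the terminal alkyne carbon) | c1ccccc1COc1cc(OC)c(OC)c(OC)c1OC#C[Li] | intermediate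
17 | 1-benzyloxy-2-ethynyloxy-3,4,5-trimethoxybenzene (ring G ethynyl ether) | c1ccccc1COc1cc(OC)c(OC)c(OC)c1OC#C | intermediate
18 | 2,4,6-trimethoxybenzaldehyde | COc1cc(OC)c(C=O)c(OC)c1 | starting material
19 | 2,4,6-trimethoxyphenyl formate | COc1cc(OC)c(OC=O)c(OC)c1 | intermediate
20 | 2,4,6-trimethoxyphenol | COc1cc(OC)c(O)c(OC)c1 | intermediate
21 | 2-[(E)-1,2-dichloroethenyl]oxy-1,3,5-trimethoxybenzene | COc1cc(OC)cc(OC)c1O/C(Cl)=C\Cl | intermediate
22 | lithium acetylide of 23 | COc1cc(OC)cc(OC)c1OC#C[Li] | intermediate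
23 | 2-ethynyloxy-1,3,5-trimethoxybenzene (ring A ethynyl ether) | COc1cc(OC)cc(OC)c1OC#C | intermediate
24 | 3,4,5-trimethoxyphenol | COc1cc(O)cc(OC)c1OC | starting material
25 | ethyl (3,4,5-trimethoxyphenoxy)acetate | CCOC(=O)COc1cc(OC)c(OC)c(OC)c1 | intermediate
26 | (3,4,5-trimethoxyphenoxy)acetic acid | OC(=O)COc1cc(OC)c(OC)c(OC)c1 | intermediate
27 | (3,4,5-trimethoxyphenoxy)acetyl chloride | ClC(=O)COc1cc(OC)c(OC)c(OC)c1 | intermediate
28 | racemic 3-ethoxy-4-(3,4,5-trimethoxyphenoxy)cyclobut-2-en-1-one (ring K cyclobutenone) | CCOC1=CC(=O)C1Oc1cc(OC)c(OC)c(OC)c1 | intermediate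
29 | A–B–C trimer, ring B phenol: ring B is a 1,4-phenylene with OH on C3 and OEt on C5; its C1 oxygen carries 2,4,6-trimethoxyphenyl (ring A), its C4 oxygen is on C1 of ring C (3,4,5-trimethoxy), whose C6 oxygen carries (E)-1,2-dichloroethenyl | COc1cc(OC)cc(OC)c1Oc1cc(O)c(c(OCC)c1)Oc1cc(OC)c(OC)c(OC)c1O/C(Cl)=C\Cl | intermediate
30 | A–B–C trimer as 29 with OMe on C3 of ring B | COc1cc(OC)cc(OC)c1Oc1cc(OC)c(c(OCC)c1)Oc1cc(OC)c(OC)c(OC)c1O/C(Cl)=C\Cl | intermediate
31 | lithium acetylide of 32 | COc1cc(OC)cc(OC)c1Oc1cc(OC)c(c(OCC)c1)Oc1cc(OC)c(OC)c(OC)c1OC#C[Li] | intermediate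
32 | A–B–C trimer ethynyl ether (ethynyl on the C6 oxygen of ring C) | COc1cc(OC)cc(OC)c1Oc1cc(OC)c(c(OCC)c1)Oc1cc(OC)c(OC)c(OC)c1OC#C | intermediate
33 | A–E pentamer, ring D phenol (OH on C3, OEt on C5 of ring D; ring E C6 oxygen carries (E)-1,2-dichloroethenyl) | COc1cc(OC)cc(OC)c1Oc1cc(OC)c(c(OCC)c1)Oc1cc(OC)c(OC)c(OC)c1Oc1cc(O)c(c(OCC)c1)Oc1cc(OC)c(OC)c(OC)c1O/C(Cl)=C\Cl | intermediate
34 | A–E pentamer as 33 with OMe on C3 of ring D | COc1cc(OC)cc(OC)c1Oc1cc(OC)c(c(OCC)c1)Oc1cc(OC)c(OC)c(OC)c1Oc1cc(OC)c(c(OCC)c1)Oc1cc(OC)c(OC)c(OC)c1O/C(Cl)=C\Cl | intermediate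
35 | lithium acetylide of 36 | COc1cc(OC)cc(OC)c1Oc1cc(OC)c(c(OCC)c1)Oc1cc(OC)c(OC)c(OC)c1Oc1cc(OC)c(c(OCC)c1)Oc1cc(OC)c(OC)c(OC)c1OC#C[Li] | intermediate
36 | A–E pentamer ethynyl ether (ethynyl on the C6 oxygen of ring E; rings B and D 3-OMe, 5-OEt) | COc1cc(OC)cc(OC)c1Oc1cc(OC)c(c(OCC)c1)Oc1cc(OC)c(OC)c(OC)c1Oc1cc(OC)c(c(OCC)c1)Oc1cc(OC)c(OC)c(OC)c1OC#C | intermediate
37 | G–H–I trimer, ring H phenol (ring G 1-OBn; ring H OH on C3, OEt on C5; ring I C6 oxygen carries (E)-1,2-dichloroethenyl) | c1ccccc1COc1cc(OC)c(OC)c(OC)c1Oc1cc(O)c(c(OCC)c1)Oc1cc(OC)c(OC)c(OC)c1O/C(Cl)=C\Cl | intermediate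
38 | G–H–I trimer as 37 with OMe on C3 of ring H | c1ccccc1COc1cc(OC)c(OC)c(OC)c1Oc1cc(OC)c(c(OCC)c1)Oc1cc(OC)c(OC)c(OC)c1O/C(Cl)=C\Cl | intermediate
39 | lithium acetylide of 40 | c1ccccc1COc1cc(OC)c(OC)c(OC)c1Oc1cc(OC)c(c(OCC)c1)Oc1cc(OC)c(OC)c(OC)c1OC#C[Li] | intermediate
40 | G–H–I trimer ethynyl ether (ethynyl on the C6 oxygen of ring I) | c1ccccc1COc1cc(OC)c(OC)c(OC)c1Oc1cc(OC)c(c(OCC)c1)Oc1cc(OC)c(OC)c(OC)c1OC#C | intermediate
41 | G–K pentamer, ring J phenol (ring G 1-OBn; ring J OH on C3, OEt on C5; ring K 3,4,5-trimethoxyphenyl) | c1ccccc1COc1cc(OC)c(OC)c(OC)c1Oc1cc(OC)c(c(OCC)c1)Oc1cc(OC)c(OC)c(OC)c1Oc1cc(O)c(c(OCC)c1)Oc1cc(OC)c(OC)c(OC)c1 | intermediate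
42 | G–K pentamer benzyl ether as 41 with OMe on C3 of ring J | c1ccccc1COc1cc(OC)c(OC)c(OC)c1Oc1cc(OC)c(c(OCC)c1)Oc1cc(OC)c(OC)c(OC)c1Oc1cc(OC)c(c(OCC)c1)Oc1cc(OC)c(OC)c(OC)c1 | intermediate
43 | G–K pentamer phenol (free OH on C1 of ring G) | Oc1cc(OC)c(OC)c(OC)c1Oc1cc(OC)c(c(OCC)c1)Oc1cc(OC)c(OC)c(OC)c1Oc1cc(OC)c(c(OCC)c1)Oc1cc(OC)c(OC)c(OC)c1 | intermediate
44 | G–K pentamer ethyl aryloxyacetate (on the C1 oxygen of ring G) | CCOC(=O)COc1cc(OC)c(OC)c(OC)c1Oc1cc(OC)c(c(OCC)c1)Oc1cc(OC)c(OC)c(OC)c1Oc1cc(OC)c(c(OCC)c1)Oc1cc(OC)c(OC)c(OC)c1 | intermediate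
45 | G–K pentamer aryloxyacetic acid | OC(=O)COc1cc(OC)c(OC)c(OC)c1Oc1cc(OC)c(c(OCC)c1)Oc1cc(OC)c(OC)c(OC)c1Oc1cc(OC)c(c(OCC)c1)Oc1cc(OC)c(OC)c(OC)c1 | intermediate
46 | G–K pentamer aryloxyacetyl chloride | ClC(=O)COc1cc(OC)c(OC)c(OC)c1Oc1cc(OC)c(c(OCC)c1)Oc1cc(OC)c(OC)c(OC)c1Oc1cc(OC)c(c(OCC)c1)Oc1cc(OC)c(OC)c(OC)c1 | intermediate
47 | racemic 3-ethoxy-4-aryloxycyclobut-2-en-1-one carrying the G–K pentamer on the C1 oxygen of ring G | CCOC1=CC(=O)C1Oc1cc(OC)c(OC)c(OC)c1Oc1cc(OC)c(c(OCC)c1)Oc1cc(OC)c(OC)c(OC)c1Oc1cc(OC)c(c(OCC)c1)Oc1cc(OC)c(OC)c(OC)c1 | intermediate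
48 | undecamer A–K, ring F with OH on C3 and OEt on C5; rings B, D, H, J 3-OMe, 5-OEt; all other hydroxyls as methyl ethers | COc1cc(OC)cc(OC)c1Oc1cc(OC)c(c(OCC)c1)Oc1cc(OC)c(OC)c(OC)c1Oc1cc(OC)c(c(OCC)c1)Oc1cc(OC)c(OC)c(OC)c1Oc1cc(O)c(c(OCC)c1)Oc1cc(OC)c(OC)c(OC)c1Oc1cc(OC)c(c(OCC)c1)Oc1cc(OC)c(OC)c(OC)c1Oc1cc(OC)c(c(OCC)c1)Oc1cc(OC)c(OC)c(OC)c1 | intermediate
49 | CNP0245174.0 | Oc1cc(O)c(Oc2cc(O)c(Oc3cc(O)c(O)c(O)c3Oc3cc(O)c(Oc4cc(O)c(O)c(O)c4Oc4cc(O)c(Oc5cc(O)c(O)c(O)c5Oc5cc(O)c(Oc6cc(O)c(O)c(O)c6Oc6cc(O)c(Oc7cc(O)c(O)c(O)c7)c(O)c6)c(O)c5)c(O)c4)c(O)c3)c(O)c2)c(O)c1 | target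

**Step count**
Total: 25 steps. Longest linear sequence: 14 steps (1 → 3 → 4 → 6 → 8 → 15 → 17 → 38 → 40 → 42 → 43 → 45 → 47 → 48 → 49).

**Steps most likely to fail**

Step 24. The vinylketene released from the pentameric cyclobutenone 47 may be captured too slowly by the equally large, dilute ynol ether 36, so that re-closure, ketene dimerization or O-acylation of the product phenol by a second vinylketene outruns ring formation. The fallback grows the right half linearly on the ynol ether, with the small cyclobutenones in excess. It sets out from 36. Heating 36 with monomer 14 (3 equiv, PhMe, 80 → 110 °C) should give the A–G heptamer with ring F as phenol F1, and MeI/K2CO3 its methyl ether F2. n-BuLi then water should convert the dichlorovinyl ether through the lithium acetylide F3 into the heptamer ethynyl ether F4. A second round with 14 should give the nonamer phenol F5, its methyl ether F6, the lithium acetylide F7 and the nonamer ethynyl ether F8. Benzannulation of F8 with ring K cyclobutenone 28 closes ring J to give the undecamer with free OH on ring J F9. BBr3 dealkylation of F9 comes back to the route at target 49, bypassing compounds 37 to 48.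

Step 23. The pentameric aryloxyketene may dimerize or be intercepted by chloride or amine before it meets ethoxyacetylene, or the vinylogous-ester cyclobutenone may be lost to the ammonium salt and to chromatography. The fallback generates the same vinylketene without a cyclobutenone, by 1,4-dehydrochlorination of an unsaturated acid chloride. It sets out from phenol 43. O-Alkylation with commercial ethyl (E)-4-chloro-3-ethoxybut-2-enoate (K2CO3, NaI cat., DMF) should give the pentamer ethyl 4-aryloxy-3-ethoxybut-2-enoate F10, LiOH the butenoic acid F11 and (COCl)2 the butenoyl chloride F12. Slow addition of Et3N to F12 and ynol ether 36 in PhMe (rt, then 80 °C) removes a γ-hydrogen and chloride to give the (aryloxy)(ethoxy)vinylketene that 47 would give on heating. Its (2+2), 4π, 6π sequence with 36 comes back to the route at 48.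

Step 25. Twenty-seven ether cleavages must all go to completion while partly dealkylated borates precipitate from CH2Cl2, and the 28-fold phenol may oxidize in air during purification. The fallback avoids handling the free phenol until the end. It sets out from 48. The crude BBr3 product is acetylated (Ac2O, pyridine, DMAP cat.) to the octacosaacetate F13, which is stable, can be purified on silica and separated from under-cleaved material (to be resubjected to BBr3). Acid-catalysed methanolysis of F13 (HCl in degassed MeOH, Ar, rt) comes back to the route at target 49.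

**Further compounds**
F1 | step 24 | A–G heptamer, ring F phenol (OH on C3, OEt on C5), ring G C6 oxygen carrying (E)-1,2-dichloroethenyl | COc1cc(OC)cc(OC)c1Oc1cc(OC)c(c(OCC)c1)Oc1cc(OC)c(OC)c(OC)c1Oc1cc(OC)c(c(OCC)c1)Oc1cc(OC)c(OC)c(OC)c1Oc1cc(O)c(c(OCC)c1)Oc1cc(OC)c(OC)c(OC)c1O/C(Cl)=C\Cl
F2 | step 24 | A–G heptamer as F1 with OMe on C3 of ring F | COc1cc(OC)cc(OC)c1Oc1cc(OC)c(c(OCC)c1)Oc1cc(OC)c(OC)c(OC)c1Oc1cc(OC)c(c(OCC)c1)Oc1cc(OC)c(OC)c(OC)c1Oc1cc(OC)c(c(OCC)c1)Oc1cc(OC)c(OC)c(OC)c1O/C(Cl)=C\Cl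
F3 | step 24 | lithium acetylide of F4 | COc1cc(OC)cc(OC)c1Oc1cc(OC)c(c(OCC)c1)Oc1cc(OC)c(OC)c(OC)c1Oc1cc(OC)c(c(OCC)c1)Oc1cc(OC)c(OC)c(OC)c1Oc1cc(OC)c(c(OCC)c1)Oc1cc(OC)c(OC)c(OC)c1OC#C[Li]
F4 | step 24 | A–G heptamer ethynyl ether (ethynyl on the C6 oxygen of ring G) | COc1cc(OC)cc(OC)c1Oc1cc(OC)c(c(OCC)c1)Oc1cc(OC)c(OC)c(OC)c1Oc1cc(OC)c(c(OCC)c1)Oc1cc(OC)c(OC)c(OC)c1Oc1cc(OC)c(c(OCC)c1)Oc1cc(OC)c(OC)c(OC)c1OC#C
F5 | step 24 | A–I nonamer, ring H phenol (OH on C3, OEt on C5), ring I C6 oxygen carrying (E)-1,2-dichloroethenyl | COc1cc(OC)cc(OC)c1Oc1cc(OC)c(c(OCC)c1)Oc1cc(OC)c(OC)c(OC)c1Oc1cc(OC)c(c(OCC)c1)Oc1cc(OC)c(OC)c(OC)c1Oc1cc(OC)c(c(OCC)c1)Oc1cc(OC)c(OC)c(OC)c1Oc1cc(O)c(c(OCC)c1)Oc1cc(OC)c(OC)c(OC)c1O/C(Cl)=C\Cl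
F6 | step 24 | A–I nonamer as F5 with OMe on C3 of ring H | COc1cc(OC)cc(OC)c1Oc1cc(OC)c(c(OCC)c1)Oc1cc(OC)c(OC)c(OC)c1Oc1cc(OC)c(c(OCC)c1)Oc1cc(OC)c(OC)c(OC)c1Oc1cc(OC)c(c(OCC)c1)Oc1cc(OC)c(OC)c(OC)c1Oc1cc(OC)c(c(OCC)c1)Oc1cc(OC)c(OC)c(OC)c1O/C(Cl)=C\Cl
F7 | step 24 | lithium acetylide of F8 | COc1cc(OC)cc(OC)c1Oc1cc(OC)c(c(OCC)c1)Oc1cc(OC)c(OC)c(OC)c1Oc1cc(OC)c(c(OCC)c1)Oc1cc(OC)c(OC)c(OC)c1Oc1cc(OC)c(c(OCC)c1)Oc1cc(OC)c(OC)c(OC)c1Oc1cc(OC)c(c(OCC)c1)Oc1cc(OC)c(OC)c(OC)c1OC#C[Li]
F8 | step 24 | A–I nonamer ethynyl ether (ethynyl on the C6 oxygen of ring I) | COc1cc(OC)cc(OC)c1Oc1cc(OC)c(c(OCC)c1)Oc1cc(OC)c(OC)c(OC)c1Oc1cc(OC)c(c(OCC)c1)Oc1cc(OC)c(OC)c(OC)c1Oc1cc(OC)c(c(OCC)c1)Oc1cc(OC)c(OC)c(OC)c1Oc1cc(OC)c(c(OCC)c1)Oc1cc(OC)c(OC)c(OC)c1OC#C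
F9 | step 24 | undecamer A–K with free OH on C3 and OEt on C5 of ring J; rings B, D, F, H 3-OMe, 5-OEt | COc1cc(OC)cc(OC)c1Oc1cc(OC)c(c(OCC)c1)Oc1cc(OC)c(OC)c(OC)c1Oc1cc(OC)c(c(OCC)c1)Oc1cc(OC)c(OC)c(OC)c1Oc1cc(OC)c(c(OCC)c1)Oc1cc(OC)c(OC)c(OC)c1Oc1cc(OC)c(c(OCC)c1)Oc1cc(OC)c(OC)c(OC)c1Oc1cc(O)c(c(OCC)c1)Oc1cc(OC)c(OC)c(OC)c1
F10 | step 23 | G–K pentamer ethyl (E)-4-aryloxy-3-ethoxybut-2-enoate (on the C1 oxygen of ring G) | CCOC(=O)/C=C(/OCC)COc1cc(OC)c(OC)c(OC)c1Oc1cc(OC)c(c(OCC)c1)Oc1cc(OC)c(OC)c(OC)c1Oc1cc(OC)c(c(OCC)c1)Oc1cc(OC)c(OC)c(OC)c1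
F11 | step 23 | G–K pentamer (E)-4-aryloxy-3-ethoxybut-2-enoic acid | OC(=O)/C=C(/OCC)COc1cc(OC)c(OC)c(OC)c1Oc1cc(OC)c(c(OCC)c1)Oc1cc(OC)c(OC)c(OC)c1Oc1cc(OC)c(c(OCC)c1)Oc1cc(OC)c(OC)c(OC)c1
F12 | step 23 | G–K pentamer (E)-4-aryloxy-3-ethoxybut-2-enoyl chloride | ClC(=O)/C=C(/OCC)COc1cc(OC)c(OC)c(OC)c1Oc1cc(OC)c(c(OCC)c1)Oc1cc(OC)c(OC)c(OC)c1Oc1cc(OC)c(c(OCC)c1)Oc1cc(OC)c(OC)c(OC)c1
F13 | step 25 | octacosaacetate of the target (all 28 hydroxyls as acetates) | CC(=O)Oc1cc(OC(C)=O)cc(OC(C)=O)c1Oc1cc(OC(C)=O)c(c(OC(C)=O)c1)Oc1cc(OC(C)=O)c(OC(C)=O)c(OC(C)=O)c1Oc1cc(OC(C)=O)c(c(OC(C)=O)c1)Oc1cc(OC(C)=O)c(OC(C)=O)c(OC(C)=O)c1Oc1cc(OC(C)=O)c(c(OC(C)=O)c1)Oc1cc(OC(C)=O)c(OC(C)=O)c(OC(C)=O)c1Oc1cc(OC(C)=O)c(c(OC(C)=O)c1)Oc1cc(OC(C)=O)c(OC(C)=O)c(OC(C)=O)c1Oc1cc(OC(C)=O)c(c(OC(C)=O)c1)Oc1cc(OC(C)=O)c(OC(C)=O)c(OC(C)=O)c1
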